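The dihydropyran ring (O1, C2–C6) is opened retrosynthetically at C2–C3 and O1–C6. The feature exploited is that O1–C2 with its methyl group is acetaldehyde, and that the C2 methyl and the C3 hydroxymethyl carbon C10 are cis, as an endo [4+2] addition delivers them. One catalytic asymmetric hetero-Diels–Alder reaction thus makes the ring, two skeletal bonds and three stereocentres from achiral partners. Its precursor is a (1E,3Z)-1-methoxy-3-silyloxypenta-1,3-diene whose terminus carries C10 as an outward-pointing PMB-oxymethyl group. In the adduct the C4 enol silane becomes the handle for the C8–C9 arm, the C6 acetal hides the C5=C6 enol ether, and C4 is set by hydroxyl-directed hydrogenation.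

Key step: step 5

Numbering used throughout: O1, C2 (CH3), C3 (C10H2OH), C4 (C8H2–C9O2R), C5 (C7O2CH3), C6. PMB = 4-methoxybenzyl, TES = triethylsilyl, TBS = tert-butyldimethylsilyl, TMS = trimethylsilyl.

Assumption: the catalyst built from (1R,2S)-1-aminoindan-2-ol is assigned to the 2S series by analogy with its behaviour towards other unbranched aliphatic aldehydes. If the sense proves opposite, the equally available (1S,2R) ligand is used.

Step 1
Reactants: 1 4-methoxybenzyl alcohol; 2 methyl acrylate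
Product: 3 methyl 3-(4-methoxybenzyloxy)propanoate
Conditions: NaH (5 mol %), 2 (2 equiv), THF, 0 °C → rt
Reagents that add atoms: none
Why: Alkoxide-catalysed oxa-Michael addition to an acrylate is a chain process that regenerates the alkoxide, and any transesterified PMB ester formed alongside is converted into the same amide in step 2.

Step 2
Reactants: 3 methyl 3-(4-methoxybenzyloxy)propanoate
Product: 4 N-methoxy-N-methyl-3-(4-methoxybenzyloxy)propanamide
Conditions: MeNH(OMe)·HCl (1.5 equiv), iPrMgCl (3 equiv), THF, −20 °C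
Reagents that add atoms: N,O-dimethylhydroxylamine hydrochloride, CNOC.Cl
Why: Aminolysis of the ester by the chloromagnesium amide (first half of the Weinreb ketone synthesis) is fast at −20 °C, where the β-alkoxy ester is not enolised and therefore does not lose 4-methoxybenzyl oxide.

Step 3
Reactants: 4 N-methoxy-N-methyl-3-(4-methoxybenzyloxy)propanamide; 5 ethynylmagnesium bromide
Product: 7 (E)-1-methoxy-5-(4-methoxybenzyloxy)pent-1-en-3-one, via ynone 6 (not isolated)
Conditions: 5 (1.5 equiv), THF, 0 °C; inverse quench into cold aq NaHSO4, extraction; crude 6 in MeOH, DABCO (10 mol %), 0 °C → rt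
Reagents that add atoms: methanol, CO
Why: The Weinreb ketone synthesis stops at the magnesium chelate so that only one ethynyl group is taken up, the acidic inverse quench keeps the released amine protonated and away from ynone 6, and the amine-catalysed conjugate addition of methanol gives the more stable E β-methoxy enone.

Step 4
Reactants: 7 (E)-1-methoxy-5-(4-methoxybenzyloxy)pent-1-en-3-one
Product: 8 (1E,3Z)-1-methoxy-5-(4-methoxybenzyloxy)-3-(triethylsilyloxy)penta-1,3-diene
Conditions: TESOTf (1.2 equiv), Et3N (2 equiv), Et2O, −78 → 0 °C; cold aq NaHCO3; Et3N-deactivated silica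
Reagents that add atoms: triethylsilyl trifluoromethanesulfonate, CC[Si](CC)(CC)OS(=O)(=O)C(F)(F)F
Why: Soft enolisation with a silyl triflate and a tertiary amine silylates the carbonyl oxygen first and then removes a proton from the future C3 in the conformer that avoids allylic strain, which gives the Z enol silane (C10 trans to the methoxyvinyl group) without expelling the β-PMB-oxy group; the triethylsilyl group allows chromatographic removal of triflate salts.

Step 5
Reactants: 8 (1E,3Z)-1-methoxy-5-(4-methoxybenzyloxy)-3-(triethylsilyloxy)penta-1,3-diene; 9 acetaldehyde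
Product: 10 (2S,3R,6S)-6-methoxy-3-[(4-methoxybenzyloxy)methyl]-2-methyl-4-(triethylsilyloxy)-3,6-dihydro-2H-pyran (all-cis)
Conditions: CrCl(L) (5 mol %; H2L = Schiff base of 3-(1-adamantyl)-5-methylsalicylaldehyde with (1R,2S)-1-aminoindan-2-ol), 9 (5 equiv), powdered 4 Å MS, no added solvent, sealed flask, 4 °C; pentane, filtration; Et3N-deactivated silica
Reagents that add atoms: none
Why: Acetaldehyde coordinates through oxygen to the Lewis-acidic trivalent chromium centre and adds to the s-cis diene in a concerted, asynchronous [4π+2π] cycloaddition in which C2–C3 runs ahead of O1–C6. The closest known reaction type is the enantioselective hetero-Diels–Alder reaction of unbranched aliphatic aldehydes with 1-alkoxy-3-silyloxy dienes under tridentate Schiff base chlorochromium catalysis. The six-membered ring O1–C2–C3–C4–C5–C6 is closed intermolecularly in this one suprafacial event, so that the C4 enol silane and the C6 methyl acetal survive in the product. C2 is controlled by the catalyst, whose adamantyl and indanyl groups leave only one carbonyl face open (the 1R,2S ligand for 2S). C3 and C6 are controlled by the diene geometry together with the endo rule: the 3Z and 1E double bonds place C10 and OMe outward and hence cis to each other, and the catalyst bound anti to the aldehyde methyl occupies the exo region, which puts the methyl endo and on the same face. The step needs enantioface, endo and pathway selectivity (no stepwise Mukaiyama aldol addition), secured in the substrate by the geometrically pure, salt-free triethylsilyl diene, whose hindered silyl group does not migrate readily, and by the polarisation of the diene, which makes the C10-bearing carbon the only nucleophilic terminus.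

Step 6
Reactants: 10 (2S,3R,6S)-6-methoxy-3-[(4-methoxybenzyloxy)methyl]-2-methyl-4-(triethylsilyloxy)-3,6-dihydro-2H-pyran
Product: 12 (2S,3R,6S)-6-methoxy-3-[(4-methoxybenzyloxy)methyl]-2-methyl-3,6-dihydro-2H-pyran-4-yl trifluoromethanesulfonate, via lithium enolate 11 (not isolated)
Conditions: MeLi (1.1 equiv), THF, −20 °C; then −78 °C, N-(5-chloropyridin-2-yl)bis(trifluoromethanesulfonimide) (1.3 equiv), −78 → −30 °C; sat. aq NH4Cl
Reagents that add atoms: N-(5-chloropyridin-2-yl)bis(trifluoromethanesulfonimide), O=S(=O)(N(c1ccc(Cl)cn1)S(=O)(=O)C(F)(F)F)C(F)(F)F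
Why: Methyllithium attacks silicon and releases the enolate regiospecifically at C4=C5 without touching C3–H (enol silane cleavage followed by O-sulfonylation); lithium enolates of methyl 2-deoxyhexopyranosid-3-uloses, which carry the same O–C(OMe)–C=C(OLi) array, can be alkylated below −20 °C, and the pyridyl triflimide traps the enolate at −78 °C faster than methoxide is lost from C6.

Step 7
Reactants: 13 hydroxytyrosol; 14 bromoacetyl bromide
Product: 15 2-(3,4-dihydroxyphenyl)ethyl bromoacetate
Conditions: 14 (1.05 equiv), dimethyl carbonate, no base, 0 °C → rt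
Reagents that add atoms: none
Why: Without base an acyl halide acylates the aliphatic hydroxyl much faster than the two phenols, the known chemoselective esterification of phenolic alcohols.

Step 8
Reactants: 15 2-(3,4-dihydroxyphenyl)ethyl bromoacetate
Product: 16 2-[3,4-bis(tert-butyldimethylsilyloxy)phenyl]ethyl bromoacetate
Conditions: TBSOTf (2.3 equiv), 2,6-lutidine (3 equiv), CH2Cl2, 0 °C
Reagents that add atoms: tert-butyldimethylsilyl trifluoromethanesulfonate, CC(C)(C)[Si](C)(C)OS(=O)(=O)C(F)(F)F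
Why: O-Silylation with a silyl triflate and the hindered, non-nucleophilic 2,6-lutidine protects both phenols without displacing the α-bromide, which imidazole or triethylamine would attack.

Step 9
Reactants: 12 (2S,3R,6S)-6-methoxy-3-[(4-methoxybenzyloxy)methyl]-2-methyl-3,6-dihydro-2H-pyran-4-yl trifluoromethanesulfonate; 16 2-[3,4-bis(tert-butyldimethylsilyloxy)phenyl]ethyl bromoacetate
Product: 18 2-[3,4-bis(tert-butyldimethylsilyloxy)phenyl]ethyl 2-{(2S,3R,6S)-6-methoxy-3-[(4-methoxybenzyloxy)methyl]-2-methyl-3,6-dihydro-2H-pyran-4-yl}acetate, via Reformatsky reagent 17 (not isolated)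
Conditions: 16 (2 equiv), Zn dust (TMSCl-activated), THF, rt → 35 °C; then 12, Pd(PPh3)4 (5 mol %), THF, 45 °C
Reagents that add atoms: none
Why: Zinc inserts into the C–Br bond and the resulting Reformatsky reagent couples with the alkenyl triflate under zerovalent palladium catalysis (Negishi-type coupling, known for alkenyl triflates); the weakly basic zinc enolate leaves C3, the acetal, the ester and the aryl silyl ethers untouched, and no stereocentre is formed.

Step 10
Reactants: 18 2-[3,4-bis(tert-butyldimethylsilyloxy)phenyl]ethyl 2-{(2S,3R,6S)-6-methoxy-3-[(4-methoxybenzyloxy)methyl]-2-methyl-3,6-dihydro-2H-pyran-4-yl}acetate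
Product: 19 2-[3,4-bis(tert-butyldimethylsilyloxy)phenyl]ethyl 2-[(2S,3R,6S)-3-(hydroxymethyl)-6-methoxy-2-methyl-3,6-dihydro-2H-pyran-4-yl]acetate
Conditions: DDQ (1.3 equiv), CH2Cl2/pH 7 phosphate buffer (10:1), 0 °C
Reagents that add atoms: none
Why: Oxidative PMB ether cleavage runs through the benzylic oxocarbenium ion under buffered neutral conditions, which spare the acid-labile allylic acetal and do not promote lactonisation, while the phenethyl CH2 of the silylated catechol has no α-oxygen and is oxidised far more slowly.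

Step 11
Reactants: 19 2-[3,4-bis(tert-butyldimethylsilyloxy)phenyl]ethyl 2-[(2S,3R,6S)-3-(hydroxymethyl)-6-methoxy-2-methyl-3,6-dihydro-2H-pyran-4-yl]acetate
Product: 20 2-[3,4-bis(tert-butyldimethylsilyloxy)phenyl]ethyl 2-[(2S,3R,4S,6S)-3-(hydroxymethyl)-6-methoxy-2-methyloxan-4-yl]acetate
Conditions: [Ir(cod)(PCy3)(py)]PF6 (5 mol %), H2 (1 atm), dry CH2Cl2, 0 °C → rt
Reagents that add atoms: none
Why: In this hydroxyl-directed homogeneous hydrogenation the C10 hydroxyl binds the cationic iridium and both hydrogens reach C4=C5 from the face that carries C10, so that C4–H is cis to the hydroxymethyl group and the arm trans (4S), against the steric bias an undirected catalyst would follow.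

Step 12
Reactants: 20 2-[3,4-bis(tert-butyldimethylsilyloxy)phenyl]ethyl 2-[(2S,3R,4S,6S)-3-(hydroxymethyl)-6-methoxy-2-methyloxan-4-yl]acetate
Product: 22 2-[3,4-bis(tert-butyldimethylsilyloxy)phenyl]ethyl 2-[(2S,3R,4R)-3-(tert-butyldimethylsilyloxymethyl)-2-methyl-3,4-dihydro-2H-pyran-4-yl]acetate, via silyl ether 21 (not isolated)
Conditions: TBSOTf (1.1 equiv), iPr2NEt (4 equiv), CH2Cl2, −78 → 0 °C; then TMSOTf (1.5 equiv), 0 °C → rt; aq NaHCO3; Et3N-deactivated silica
Reagents that add atoms: tert-butyldimethylsilyl trifluoromethanesulfonate, CC(C)(C)[Si](C)(C)OS(=O)(=O)C(F)(F)F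
Why: The primary alcohol is silylated first, then the silyl triflate ionises the C6 acetal and the amine removes a C5 proton from the oxocarbenium ion (known silyl-triflate-induced conversion of an acetal into an enol ether); only C5 carries protons next to C6, and C2, C3 and C4 are not involved (the 4R descriptor reflects a priority change only).

Step 13
Reactants: 22 2-[3,4-bis(tert-butyldimethylsilyloxy)phenyl]ethyl 2-[(2S,3R,4R)-3-(tert-butyldimethylsilyloxymethyl)-2-methyl-3,4-dihydro-2H-pyran-4-yl]acetate; 23 trichloroacetyl chloride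
Product: 24 2-[3,4-bis(tert-butyldimethylsilyloxy)phenyl]ethyl 2-[(2S,3R,4S)-3-(tert-butyldimethylsilyloxymethyl)-2-methyl-5-(trichloroacetyl)-3,4-dihydro-2H-pyran-4-yl]acetate
Conditions: 23 (3 equiv), pyridine (3.5 equiv), CH2Cl2, 0 °C → rt
Reagents that add atoms: none
Why: Enol ethers are C-acylated at the β-carbon by trichloroacetyl chloride and pyridine (attack of C5, then loss of H5 from the oxocarbenium ion), the standard entry to the C5 acyl group of iridoid-type dihydropyrans, and the masked C10 hydroxyl cannot be O-acylated.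

Step 14
Reactants: 24 2-[3,4-bis(tert-butyldimethylsilyloxy)phenyl]ethyl 2-[(2S,3R,4S)-3-(tert-butyldimethylsilyloxymethyl)-2-methyl-5-(trichloroacetyl)-3,4-dihydro-2H-pyran-4-yl]acetate
Product: 25 methyl (2S,3R,4S)-4-(2-{2-[3,4-bis(tert-butyldimethylsilyloxy)phenyl]ethoxy}-2-oxoethyl)-3-(tert-butyldimethylsilyloxymethyl)-2-methyl-3,4-dihydro-2H-pyran-5-carboxylate
Conditions: MeOH/CH2Cl2 (4:1), Et3N (3 equiv), DMAP (10 mol %), argon, 0 °C → rt
Reagents that add atoms: methanol, CO
Why: In this haloform-type cleavage methanol adds to the strongly activated trichloromethyl ketone and trichloromethanide leaves, which needs only a tertiary amine and is far faster than transesterification at C9; partial loss of aryl silyl groups would be harmless because they fall in step 15.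

Step 15
Reactants: 25 methyl (2S,3R,4S)-4-(2-{2-[3,4-bis(tert-butyldimethylsilyloxy)phenyl]ethoxy}-2-oxoethyl)-3-(tert-butyldimethylsilyloxymethyl)-2-methyl-3,4-dihydro-2H-pyran-5-carboxylate
Product: 26 methyl (2S,3R,4S)-4-{2-[2-(3,4-dihydroxyphenyl)ethoxy]-2-oxoethyl}-3-(hydroxymethyl)-2-methyl-3,4-dihydro-2H-pyran-5-carboxylate (target)
Conditions: HF·pyridine, extra pyridine, THF, plastic vessel, argon, 0 °C → rt; pH 7 buffer
Reagents that add atoms: none
Why: Buffered HF·pyridine removes all three silyl ethers under weakly acidic conditions, which avoids the alkoxide and phenoxide that basic fluoride would generate and that would close the δ-lactone onto C9 or expose the catechol to oxidation.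

Compound list

1 | 4-methoxybenzyl alcohol | COc1ccc(CO)cc1 | starting material
2 | methyl acrylate | C=CC(=O)OC | starting material
3 | methyl 3-(4-methoxybenzyloxy)propanoate | COC(=O)CCOCc1ccc(OC)cc1 | intermediate
4 | N-methoxy-N-methyl-3-(4-methoxybenzyloxy)propanamide | CON(C)C(=O)CCOCc1ccc(OC)cc1 | intermediate
5 | ethynylmagnesium bromide | C#C[Mg]Br | starting material
6 | 5-(4-methoxybenzyloxy)pent-1-yn-3-one | C#CC(=O)CCOCc1ccc(OC)cc1 | intermediate
7 | (E)-1-methoxy-5-(4-methoxybenzyloxy)pent-1-en-3-one | CO/C=C/C(=O)CCOCc1ccc(OC)cc1 | intermediate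
8 | (1E,3Z)-1-methoxy-5-(4-methoxybenzyloxy)-3-(triethylsilyloxy)penta-1,3-diene | CO/C=C/C(O[Si](CC)(CC)CC)=C/COCc1ccc(OC)cc1 | intermediate
9 | acetaldehyde | CC=O | starting material
10 | (2S,3R,6S)-6-methoxy-3-[(4-methoxybenzyloxy)methyl]-2-methyl-4-(triethylsilyloxy)-3,6-dihydro-2H-pyran | C[C@@H]1O[C@H](OC)C=C(O[Si](CC)(CC)CC)[C@@H]1COCc2ccc(OC)cc2 | intermediate
11 | lithium (2S,3R,6S)-6-methoxy-3-[(4-methoxybenzyloxy)methyl]-2-methyl-3,6-dihydro-2H-pyran-4-olate | C[C@@H]1O[C@H](OC)C=C([O-])[C@@H]1COCc2ccc(OC)cc2.[Li+] | intermediate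
12 | (2S,3R,6S)-6-methoxy-3-[(4-methoxybenzyloxy)methyl]-2-methyl-3,6-dihydro-2H-pyran-4-yl trifluoromethanesulfonate | C[C@@H]1O[C@H](OC)C=C(OS(=O)(=O)C(F)(F)F)[C@@H]1COCc2ccc(OC)cc2 | intermediate
13 | hydroxytyrosol | OCCc1ccc(O)c(O)c1 | starting material
14 | bromoacetyl bromide | BrCC(=O)Br | starting material
15 | 2-(3,4-dihydroxyphenyl)ethyl bromoacetate | BrCC(=O)OCCc1ccc(O)c(O)c1 | intermediate
16 | 2-[3,4-bis(tert-butyldimethylsilyloxy)phenyl]ethyl bromoacetate | BrCC(=O)OCCc1ccc(O[Si](C)(C)C(C)(C)C)c(O[Si](C)(C)C(C)(C)C)c1 | intermediate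
17 | bromozinc Reformatsky reagent of 16 | Br[Zn]CC(=O)OCCc1ccc(O[Si](C)(C)C(C)(C)C)c(O[Si](C)(C)C(C)(C)C)c1 | intermediate
18 | 2-[3,4-bis(tert-butyldimethylsilyloxy)phenyl]ethyl 2-{(2S,3R,6S)-6-methoxy-3-[(4-methoxybenzyloxy)methyl]-2-methyl-3,6-dihydro-2H-pyran-4-yl}acetate | C[C@@H]1O[C@H](OC)C=C(CC(=O)OCCc2ccc(O[Si](C)(C)C(C)(C)C)c(O[Si](C)(C)C(C)(C)C)c2)[C@@H]1COCc3ccc(OC)cc3 | intermediate
19 | 2-[3,4-bis(tert-butyldimethylsilyloxy)phenyl]ethyl 2-[(2S,3R,6S)-3-(hydroxymethyl)-6-methoxy-2-methyl-3,6-dihydro-2H-pyran-4-yl]acetate | C[C@@H]1O[C@H](OC)C=C(CC(=O)OCCc2ccc(O[Si](C)(C)C(C)(C)C)c(O[Si](C)(C)C(C)(C)C)c2)[C@@H]1CO | intermediate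
20 | 2-[3,4-bis(tert-butyldimethylsilyloxy)phenyl]ethyl 2-[(2S,3R,4S,6S)-3-(hydroxymethyl)-6-methoxy-2-methyloxan-4-yl]acetate | C[C@@H]1O[C@H](OC)C[C@@H](CC(=O)OCCc2ccc(O[Si](C)(C)C(C)(C)C)c(O[Si](C)(C)C(C)(C)C)c2)[C@@H]1CO | intermediate
21 | 2-[3,4-bis(tert-butyldimethylsilyloxy)phenyl]ethyl 2-[(2S,3R,4S,6S)-3-(tert-butyldimethylsilyloxymethyl)-6-methoxy-2-methyloxan-4-yl]acetate | C[C@@H]1O[C@H](OC)C[C@@H](CC(=O)OCCc2ccc(O[Si](C)(C)C(C)(C)C)c(O[Si](C)(C)C(C)(C)C)c2)[C@@H]1CO[Si](C)(C)C(C)(C)C | intermediate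
22 | 2-[3,4-bis(tert-butyldimethylsilyloxy)phenyl]ethyl 2-[(2S,3R,4R)-3-(tert-butyldimethylsilyloxymethyl)-2-methyl-3,4-dihydro-2H-pyran-4-yl]acetate | C[C@@H]1OC=C[C@@H](CC(=O)OCCc2ccc(O[Si](C)(C)C(C)(C)C)c(O[Si](C)(C)C(C)(C)C)c2)[C@@H]1CO[Si](C)(C)C(C)(C)C | intermediate
23 | trichloroacetyl chloride | ClC(=O)C(Cl)(Cl)Cl | starting material
24 | 2-[3,4-bis(tert-butyldimethylsilyloxy)phenyl]ethyl 2-[(2S,3R,4S)-3-(tert-butyldimethylsilyloxymethyl)-2-methyl-5-(trichloroacetyl)-3,4-dihydro-2H-pyran-4-yl]acetate | C[C@@H]1OC=C(C(=O)C(Cl)(Cl)Cl)[C@@H](CC(=O)OCCc2ccc(O[Si](C)(C)C(C)(C)C)c(O[Si](C)(C)C(C)(C)C)c2)[C@@H]1CO[Si](C)(C)C(C)(C)C | intermediate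
25 | methyl (2S,3R,4S)-4-(2-{2-[3,4-bis(tert-butyldimethylsilyloxy)phenyl]ethoxy}-2-oxoethyl)-3-(tert-butyldimethylsilyloxymethyl)-2-methyl-3,4-dihydro-2H-pyran-5-carboxylate | C[C@@H]1OC=C(C(=O)OC)[C@@H](CC(=O)OCCc2ccc(O[Si](C)(C)C(C)(C)C)c(O[Si](C)(C)C(C)(C)C)c2)[C@@H]1CO[Si](C)(C)C(C)(C)C | intermediate
26 | methyl (2S,3R,4S)-4-{2-[2-(3,4-dihydroxyphenyl)ethoxy]-2-oxoethyl}-3-(hydroxymethyl)-2-methyl-3,4-dihydro-2H-pyran-5-carboxylate | COC(=O)C1=CO[C@@H](C)[C@@H](CO)[C@@H]1CC(=O)OCCc1ccc(O)c(O)c1 | target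

Total step count: 15. Longest linear sequence: 13 (steps 1–6 and 9–15); steps 7 and 8 form the side branch.

Steps most likely to fail

**Step 5.** Turnover may be slow because the reacting diene terminus carries C10. Volatile acetaldehyde may be lost to self-condensation. The reaction may also leak into a stepwise Mukaiyama aldol pathway. Each of these would erode endo and enantiofacial selectivity.

Fallback: the C2–C3 bond is made by a reagent-controlled boron aldol reaction, setting out from enone 7 and acetaldehyde 9.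
- Diisopinocampheylboron triflate (the antipode leading to the 2S,3R series) and iPr2NEt form the Z enol borinate. Its chair transition state should give the syn aldol (1E,4R,5S)-5-hydroxy-1-methoxy-4-[(4-methoxybenzyloxy)methyl]hex-1-en-3-one F1.
- Catalytic trifluoroacetic acid closes F1 by oxa-Michael addition and loss of methanol to (2S,3R)-3-[(4-methoxybenzyloxy)methyl]-2-methyl-2,3-dihydro-4H-pyran-4-one F2.
- 1,2-Addition of Reformatsky reagent 17, as known for 3-alkoxyenones, gives the tertiary carbinol at C4 F3. Its C4 configuration is lost in the next operation.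
- PPTS in methanol transposes the allylic alcohol (Ferrier-type) to the methyl acetal, expected mainly as the C6 epimer of 18 F4.
- The conditions of steps 10, 11 and 12 then lead through the C6 epimer of 19 F5, the C6 epimer of 20 F6 and the C6 epimer of 21 F7.
- The series comes back to the route at 22, where C6 is no longer stereogenic.

**Step 6.** Cleavage of the triethylsilyl–oxygen bond by methyllithium may need a temperature at which the enolate begins to expel methoxide from C6 and collapses to the dihydropyranone.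

Fallback: the enolate is made by deprotonation instead of desilylation, setting out from 10.
- Buffered desilylation (Bu4NF/AcOH, THF, 0 °C) protonates the enolate as it forms and gives (2S,3R,6S)-6-methoxy-3-[(4-methoxybenzyloxy)methyl]-2-methyloxan-4-one F8.
- Kinetic deprotonation with LDA at −78 °C removes a proton from the unhindered C5 methylene rather than the tertiary C3–H. This gives enolate 11 at a temperature where it should persist.
- The same pyridyl triflimide returns the material to the route at 12.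

**Step 13.** C-acylation at C5 is slowed by the adjacent branched C4. Addition of HCl to the enol ether or loss of silyl groups may then compete. The following methanolysis also has to choose among three carbonyl groups.

Fallback: the ester carbon is brought in as a formyl group, setting out from 22.
- Vilsmeier–Haack formylation (POCl3, DMF, 0 °C; aq NaOAc) uses the smaller chloroiminium electrophile and gives 2-[3,4-bis(tert-butyldimethylsilyloxy)phenyl]ethyl 2-[(2S,3R,4S)-3-(tert-butyldimethylsilyloxymethyl)-5-formyl-2-methyl-3,4-dihydro-2H-pyran-4-yl]acetate F9.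
- Pinnick oxidation (NaClO2, NaH2PO4, 2-methylbut-2-ene, tBuOH/H2O) gives (2S,3R,4S)-4-(2-{2-[3,4-bis(tert-butyldimethylsilyloxy)phenyl]ethoxy}-2-oxoethyl)-3-(tert-butyldimethylsilyloxymethyl)-2-methyl-3,4-dihydro-2H-pyran-5-carboxylic acid F10.
- (Trimethylsilyl)diazomethane in toluene/MeOH comes back to the route at 25, without base and without methanolysis.

Further compounds

F1 | step 5 | (1E,4R,5S)-5-hydroxy-1-methoxy-4-[(4-methoxybenzyloxy)methyl]hex-1-en-3-one | C[C@H](O)[C@@H](COCc1ccc(OC)cc1)C(=O)/C=C/OC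
F2 | step 5 | (2S,3R)-3-[(4-methoxybenzyloxy)methyl]-2-methyl-2,3-dihydro-4H-pyran-4-one | C[C@@H]1OC=CC(=O)[C@@H]1COCc2ccc(OC)cc2
F3 | step 5 | tertiary carbinol at C4: 2-[3,4-bis(tert-butyldimethylsilyloxy)phenyl]ethyl 2-{(2S,3R,4S)-4-hydroxy-3-[(4-methoxybenzyloxy)methyl]-2-methyl-3,4-dihydro-2H-pyran-4-yl}acetate | C[C@@H]1OC=C[C@@](O)(CC(=O)OCCc2ccc(O[Si](C)(C)C(C)(C)C)c(O[Si](C)(C)C(C)(C)C)c2)[C@@H]1COCc3ccc(OC)cc3
F4 | step 5 | C6 epimer of 18 (2S,3R,6R) | C[C@@H]1O[C@@H](OC)C=C(CC(=O)OCCc2ccc(O[Si](C)(C)C(C)(C)C)c(O[Si](C)(C)C(C)(C)C)c2)[C@@H]1COCc3ccc(OC)cc3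
F5 | step 5 | C6 epimer of 19 (2S,3R,6R) | C[C@@H]1O[C@@H](OC)C=C(CC(=O)OCCc2ccc(O[Si](C)(C)C(C)(C)C)c(O[Si](C)(C)C(C)(C)C)c2)[C@@H]1CO
F6 | step 5 | C6 epimer of 20 (2S,3R,4S,6R) | C[C@@H]1O[C@@H](OC)C[C@@H](CC(=O)OCCc2ccc(O[Si](C)(C)C(C)(C)C)c(O[Si](C)(C)C(C)(C)C)c2)[C@@H]1CO
F7 | step 5 | C6 epimer of 21 (2S,3R,4S,6R) | C[C@@H]1O[C@@H](OC)C[C@@H](CC(=O)OCCc2ccc(O[Si](C)(C)C(C)(C)C)c(O[Si](C)(C)C(C)(C)C)c2)[C@@H]1CO[Si](C)(C)C(C)(C)C
F8 | step 6 | (2S,3R,6S)-6-methoxy-3-[(4-methoxybenzyloxy)methyl]-2-methyloxan-4-one | C[C@@H]1O[C@H](OC)CC(=O)[C@@H]1COCc2ccc(OC)cc2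
F9 | step 13 | 2-[3,4-bis(tert-butyldimethylsilyloxy)phenyl]ethyl 2-[(2S,3R,4S)-3-(tert-butyldimethylsilyloxymethyl)-5-formyl-2-methyl-3,4-dihydro-2H-pyran-4-yl]acetate | C[C@@H]1OC=C(C=O)[C@@H](CC(=O)OCCc2ccc(O[Si](C)(C)C(C)(C)C)c(O[Si](C)(C)C(C)(C)C)c2)[C@@H]1CO[Si](C)(C)C(C)(C)C
F10 | step 13 | (2S,3R,4S)-4-(2-{2-[3,4-bis(tert-butyldimethylsilyloxy)phenyl]ethoxy}-2-oxoethyl)-3-(tert-butyldimethylsilyloxymethyl)-2-methyl-3,4-dihydro-2H-pyran-5-carboxylic acid | C[C@@H]1OC=C(C(=O)O)[C@@H](CC(=O)OCCc2ccc(O[Si](C)(C)C(C)(C)C)c(O[Si](C)(C)C(C)(C)C)c2)[C@@H]1CO[Si](C)(C)C(C)(C)C
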